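**Plan**

1. The target is read as the meso-type 8–8′ dimer of resveratrol: two identical 4-hydroxyphenyl–C–C(3,5-dihydroxyphenyl) halves joined at indane C1–C2, one half closed onto the resorcinol ring of the other. Retrosynthesis cuts, in this order: the six O–benzyl bonds; the carbinol C–H (back to an aryl ketone); the ring bond C3–C3a; the C–H of a sacrificial carbinol at C3 (back to a meso 1,4-diketone); the central bond C1–C2 (dimerisation of one deoxybenzoin); the aryl–CH2 bond of that ketone.
2. Forward: a ketone α-arylation gives the C6–C2–C6 ketone, oxidative enolate coupling joins two of them into the whole open-chain skeleton, and the only ring to be made, the five-membered ring of the indane, is closed from C3 to C3a.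
3. What makes the closure possible: C3 bears a 4-oxygenated phenyl ring, so a cation at C3 is a quinoid oxocarbenium ion, and C3a of the resorcinol ring, ortho to O-4 and para to O-6, lies five atoms round (C3, C2, C1, C7a, C3a). The carbinol carbon is held as a ketone so that only C3 can ionise.
4. Stereochemistry: the C1/C2 relative configuration comes from the meso diketone (equilibration, crystallisation). The absolute sense comes from one CBS reduction that chooses between the two enantiotopic carbonyls. From the surviving C2 centre, substrate control sets C3 (kinetic) and C1 (thermodynamic) in the ring closure. The carbinol carbon is set by a second CBS reduction matched with Felkin–Anh control.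

Key step: step 4

Remark on the chemistry: in both CBS reductions the sense of induction depends on whether the aryl group or the branched alkyl side of the ketone acts as the large substituent, and is to be established on the first run.

Step 1
Reactants: 1 1,3-bis(benzyloxy)-5-bromobenzene; 2 1-[4-(benzyloxy)phenyl]ethan-1-one
Product: 3 2-[3,5-bis(benzyloxy)phenyl]-1-[4-(benzyloxy)phenyl]ethan-1-one
Conditions: Pd2(dba)3 (1.5 mol%), rac-BINAP (3.6 mol%), NaOtBu (1.3 equiv), 2 (1.2 equiv), THF, 70 °C
Reagents that add atoms: none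
Why: Palladium-catalysed ketone α-arylation (Buchwald–Hartwig type), in which oxidative addition of zerovalent palladium into the C–Br bond, enolate transmetalation and reductive elimination form the aryl–CH2 bond, monoarylation being favoured by the bisphosphine and the slight excess of the methyl ketone.

Step 2
Reactants: 3 2-[3,5-bis(benzyloxy)phenyl]-1-[4-(benzyloxy)phenyl]ethan-1-one (two molecules)
Product: 7 meso-(2R,3S)-2,3-bis[3,5-bis(benzyloxy)phenyl]-1,4-bis[4-(benzyloxy)phenyl]butane-1,4-dione, via lithium enolate 4 (not isolated), via α-iodo ketone 5 (not isolated), via racemic diketone 6 (not isolated)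
Conditions: LiN(SiMe3)2 (1.05 equiv), THF, –78 °C; I2 (0.5 equiv), –78 °C → rt; then DBU (0.2 equiv), toluene/EtOH, 60 °C → rt, crystallisation
Reagents that add atoms: none
Why: Oxidative enolate homocoupling (the classical bidesyl synthesis), in which iodination of one enolate and displacement of iodide by a second join the two α-carbons and build the whole carbon skeleton; both new stereocentres are enolisable, so DBU equilibration with crystallisation of the less soluble centrosymmetric meso isomer (crystallisation-induced diastereomer transformation) should funnel the mixture to 7.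

Step 3
Reactants: 7 meso-(2R,3S)-2,3-bis[3,5-bis(benzyloxy)phenyl]-1,4-bis[4-(benzyloxy)phenyl]butane-1,4-dione
Product: 8 (2R,3S,4S)-2,3-bis[3,5-bis(benzyloxy)phenyl]-1,4-bis[4-(benzyloxy)phenyl]-4-hydroxybutan-1-one
Conditions: Me-CBS (0.3 equiv, the enantiomer that gives the (S)-carbinol), BH3·SMe2 (0.6 equiv, slow addition), CH2Cl2/THF, –20 °C; MeOH; chromatography
Reagents that add atoms: none
Why: CBS reduction used as a desymmetrisation: the chosen Me-CBS should give the (S)-carbinol, and only at the carbonyl next to the (S)-configured α-carbon of 7 is that also the Felkin–Anh product (hydride anti to the α-aryl group), so this matched carbonyl should be reduced faster and the new C4 carbinol, itself sacrificial, fixes the absolute sense of C2/C3, while the remaining mismatched carbonyl resists over-reduction and the diastereomeric hydroxy ketone from attack at the other carbonyl is removed by chromatography.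

Step 4
Reactants: 8 (2R,3S,4S)-2,3-bis[3,5-bis(benzyloxy)phenyl]-1,4-bis[4-(benzyloxy)phenyl]-4-hydroxybutan-1-one
Product: 10 [(1R,2S,3R)-4,6-bis(benzyloxy)-2-[3,5-bis(benzyloxy)phenyl]-3-[4-(benzyloxy)phenyl]-2,3-dihydro-1H-inden-1-yl][4-(benzyloxy)phenyl]methanone, via benzylic cation 9 (not isolated)
Conditions: BF3·OEt2 (0.3 equiv), CH2Cl2 (0.01 M), –40 → 0 °C; Et3N; then DBU (0.1 equiv), CH2Cl2, rt
Reagents that add atoms: none
Why: BF3 ionises the only carbinol of 8 (C4–OH, benzylic to a 4-benzyloxyphenyl ring) to the quinoid-stabilised cation 9, while the C1 ketone cannot ionise and so shields the future carbinol carbon; the 3,5-bis(benzyloxy)phenyl ring on C2 then attacks the cation through its ring carbon ortho to one benzyloxy group and para to the other, and loss of a proton restores the arene, the closest known reaction type being the acid-promoted Friedel–Crafts cyclialkylation of benzylic alcohols onto dialkoxyarenes that gives 1-arylindanes and aryltetralins. The closure is 5-exo-trig on the quinoid form of 9 (the C=C that is consumed lies outside the new five-membered ring) and gives the indane. The new stereocentre (indane C3) is controlled by the neighbouring aryl-bearing carbon (indane C2): the transition state that keeps the two adjacent aryl groups on opposite faces avoids their eclipsing, so C3 should form trans to C2. Indane C1, α to the ketone, inherits its trans relation from the meso backbone and, being enolisable, is held or returned there by the DBU equilibration, the all-trans arrangement being the most stable. The selectivities needed are regioselectivity, secured by geometry because only the aryl ring on C2 of 8 can reach C4 through a five-membered ring (the ring on C3 would close a four-membered ring) and its two ortho positions are equivalent, and retention of the C3 stereocentre of 8 (indane C2), which alone carries the absolute configuration through the cation and is protected by ring closure outrunning loss of the adjacent proton (high dilution, low temperature, strongly activated nucleophile).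

Step 5
Reactants: 10 [(1R,2S,3R)-4,6-bis(benzyloxy)-2-[3,5-bis(benzyloxy)phenyl]-3-[4-(benzyloxy)phenyl]-2,3-dihydro-1H-inden-1-yl][4-(benzyloxy)phenyl]methanone
Product: 11 (R)-[(1R,2S,3R)-4,6-bis(benzyloxy)-2-[3,5-bis(benzyloxy)phenyl]-3-[4-(benzyloxy)phenyl]-2,3-dihydro-1H-inden-1-yl][4-(benzyloxy)phenyl]methanol
Conditions: Me-CBS (0.5 equiv, the matched enantiomer, which gives 11), BH3·SMe2 (1.0 equiv), THF, –20 → 0 °C; MeOH
Reagents that add atoms: none
Why: CBS reduction in which the chosen Me-CBS should deliver hydride to the carbonyl face that gives the (R)-carbinol, the same face that Felkin–Anh attack anti to the ring-fusion aryl carbon C7a at indane C1 prefers, so reagent and substrate control reinforce each other, and the neutral borane conditions leave the enolisable C1 untouched.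

Step 6
Reactants: 11 (R)-[(1R,2S,3R)-4,6-bis(benzyloxy)-2-[3,5-bis(benzyloxy)phenyl]-3-[4-(benzyloxy)phenyl]-2,3-dihydro-1H-inden-1-yl][4-(benzyloxy)phenyl]methanol
Product: 12 (1R,2S,3R)-2-(3,5-dihydroxyphenyl)-1-[(R)-hydroxy(4-hydroxyphenyl)methyl]-3-(4-hydroxyphenyl)-2,3-dihydro-1H-indene-4,6-diol
Conditions: H2 (1 atm), Pd/C (10 wt%), EtOAc/MeOH, rt
Reagents that add atoms: none
Why: Hydrogenolysis of the six aryl benzyl ethers over Pd/C under neutral conditions, where O-benzyl cleavage is much faster than hydrogenolysis of the hindered secondary benzylic carbinol (as in debenzylations that leave aryl ethanolamine carbinols intact), and no stereocentre is touched.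

**Compound list**

1 | 1,3-bis(benzyloxy)-5-bromobenzene | Brc1cc(OCc2ccccc2)cc(OCc2ccccc2)c1 | starting material
2 | 1-[4-(benzyloxy)phenyl]ethan-1-one | CC(=O)c1ccc(OCc2ccccc2)cc1 | starting material
3 | 2-[3,5-bis(benzyloxy)phenyl]-1-[4-(benzyloxy)phenyl]ethan-1-one | O=C(Cc1cc(OCc2ccccc2)cc(OCc2ccccc2)c1)c1ccc(OCc2ccccc2)cc1 | intermediate
4 | lithium (Z)-enolate of 3 | [Li+].[O-]/C(=C\c1cc(OCc2ccccc2)cc(OCc2ccccc2)c1)c1ccc(OCc2ccccc2)cc1 | intermediate
5 | 2-[3,5-bis(benzyloxy)phenyl]-1-[4-(benzyloxy)phenyl]-2-iodoethan-1-one (racemic) | O=C(C(I)c1cc(OCc2ccccc2)cc(OCc2ccccc2)c1)c1ccc(OCc2ccccc2)cc1 | intermediate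
6 | (2RS,3RS)-2,3-bis[3,5-bis(benzyloxy)phenyl]-1,4-bis[4-(benzyloxy)phenyl]butane-1,4-dione (racemic chiral diastereomer, the 2S,3S enantiomer drawn) | O=C(c1ccc(OCc2ccccc2)cc1)[C@H](c1cc(OCc2ccccc2)cc(OCc2ccccc2)c1)[C@@H](c1cc(OCc2ccccc2)cc(OCc2ccccc2)c1)C(=O)c1ccc(OCc2ccccc2)cc1 | intermediate
7 | meso-(2R,3S)-2,3-bis[3,5-bis(benzyloxy)phenyl]-1,4-bis[4-(benzyloxy)phenyl]butane-1,4-dione | O=C(c1ccc(OCc2ccccc2)cc1)[C@H](c1cc(OCc2ccccc2)cc(OCc2ccccc2)c1)[C@H](c1cc(OCc2ccccc2)cc(OCc2ccccc2)c1)C(=O)c1ccc(OCc2ccccc2)cc1 | intermediate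
8 | (2R,3S,4S)-2,3-bis[3,5-bis(benzyloxy)phenyl]-1,4-bis[4-(benzyloxy)phenyl]-4-hydroxybutan-1-one | c1ccccc1COc1ccc(cc1)[C@@H](O)[C@H](c1cc(OCc2ccccc2)cc(OCc2ccccc2)c1)[C@H](c1cc(OCc2ccccc2)cc(OCc2ccccc2)c1)C(=O)c1ccc(OCc2ccccc2)cc1 | intermediate
9 | (2S,3R)-2,3-bis[3,5-bis(benzyloxy)phenyl]-1,4-bis[4-(benzyloxy)phenyl]-4-oxobutan-1-ylium (the 4-benzyloxybenzylic cation formed from 8 by loss of the C4 hydroxyl) | c1ccccc1COc1ccc(cc1)[CH+][C@H](c1cc(OCc2ccccc2)cc(OCc2ccccc2)c1)[C@H](c1cc(OCc2ccccc2)cc(OCc2ccccc2)c1)C(=O)c1ccc(OCc2ccccc2)cc1 | intermediate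
10 | [(1R,2S,3R)-4,6-bis(benzyloxy)-2-[3,5-bis(benzyloxy)phenyl]-3-[4-(benzyloxy)phenyl]-2,3-dihydro-1H-inden-1-yl][4-(benzyloxy)phenyl]methanone | c1ccccc1COc1ccc([C@@H]2c3c(OCc4ccccc4)cc(OCc4ccccc4)cc3[C@H](C(=O)c3ccc(OCc4ccccc4)cc3)[C@H]2c2cc(OCc3ccccc3)cc(OCc3ccccc3)c2)cc1 | intermediate
11 | (R)-[(1R,2S,3R)-4,6-bis(benzyloxy)-2-[3,5-bis(benzyloxy)phenyl]-3-[4-(benzyloxy)phenyl]-2,3-dihydro-1H-inden-1-yl][4-(benzyloxy)phenyl]methanol | c1ccccc1COc1ccc([C@@H]2c3c(OCc4ccccc4)cc(OCc4ccccc4)cc3[C@H]([C@@H](O)c3ccc(OCc4ccccc4)cc3)[C@H]2c2cc(OCc3ccccc3)cc(OCc3ccccc3)c2)cc1 | intermediate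
12 | (1R,2S,3R)-2-(3,5-dihydroxyphenyl)-1-[(R)-hydroxy(4-hydroxyphenyl)methyl]-3-(4-hydroxyphenyl)-2,3-dihydro-1H-indene-4,6-diol | Oc1ccc([C@@H]2c3c(O)cc(O)cc3[C@H]([C@@H](O)c3ccc(O)cc3)[C@H]2c2cc(O)cc(O)c2)cc1 | target

**Totals**

Total step count: 6. Longest linear sequence: 6 steps (from 1 or 2 to 12).

**Steps most likely to fail, with fallbacks**

Step 3. What may go wrong: insufficient discrimination between the two enantiotopic carbonyl groups, over-reduction to the diol, or failure to separate the diastereomeric hydroxy ketone that stems from reduction of the other carbonyl. Each would lower the enantiomeric purity that enters the ring closure. The fallback introduces the absolute configuration later, by resolution instead of desymmetrisation. It sets out from 7: unselective mono-reduction (NaBH4, 0.3 equiv, THF/MeOH, –20 °C) should give the racemic hydroxy ketone F1, and the conditions of step 4 should turn it into the racemic indanyl ketone F2. A kinetic resolution of F2 with Me-CBS (the enantiomer that gives the (R)-carbinol) and a deficit of BH3·SMe2 (about 0.3 equiv) should reduce the matched enantiomer to 11. The mismatched enantiomer should stay a ketone or, where it is reduced under catalyst control, end as the diastereomeric carbinol on the mirror-image indane F3. Both are removed by chromatography, and the route is rejoined at 11.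

Step 4 (key step). What may go wrong: loss of the proton next to the cation followed by re-protonation (erosion of enantiomeric purity), stalling through reversible capture of the cation by the ketone oxygen, or intermolecular alkylation. The fallback uses a neutral quinone methide in place of a free cation. It sets out from 8: hydrogenolysis (H2, Pd/C, EtOAc/MeOH, rt) should give the hexaphenol hydroxy ketone F4. In aqueous HFIP with a trace of HCO2H at 40 °C the 4-hydroxybenzylic alcohol should lose water to the para-quinone methide F5, and the free resorcinol ring should add to it in the same 5-exo sense to give the hexaphenol indanyl ketone F6. Re-benzylation (BnBr, K2CO3, acetone, 50 °C) rejoins the route at 10.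

Step 5. What may go wrong: poor facial selectivity, or hydride delivery to the opposite face if the conformational bias of the crowded indane overrides the catalyst. The fallback uses inversion instead of direct reduction. It sets out from 10: reduction with a reagent that favours the opposite face (for example BH3·SMe2 with the Me-CBS enantiomer that delivers F7, or LiBH(s-Bu)3, THF, –78 °C) should give the (S)-configured epimeric carbinol F7. Mitsunobu inversion (4-nitrobenzoic acid, PPh3, DIAD, toluene, 0 °C → rt) should give the (R)-4-nitrobenzoate F8, and methanolysis (K2CO3, MeOH/THF, rt) rejoins the route at 11.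

**Further compounds**

F1 | step 3 | racemic (2R*,3S*,4S*)-2,3-bis[3,5-bis(benzyloxy)phenyl]-1,4-bis[4-(benzyloxy)phenyl]-4-hydroxybutan-1-one (racemate of 8, mirror-image component drawn) | c1ccccc1COc1ccc(cc1)[C@H](O)[C@@H](c1cc(OCc2ccccc2)cc(OCc2ccccc2)c1)[C@@H](c1cc(OCc2ccccc2)cc(OCc2ccccc2)c1)C(=O)c1ccc(OCc2ccccc2)cc1
F2 | step 3 | racemic [(1R*,2S*,3R*)-4,6-bis(benzyloxy)-2-[3,5-bis(benzyloxy)phenyl]-3-[4-(benzyloxy)phenyl]-2,3-dihydro-1H-inden-1-yl][4-(benzyloxy)phenyl]methanone (racemate of 10, mirror-image component drawn) | c1ccccc1COc1ccc([C@H]2c3c(OCc4ccccc4)cc(OCc4ccccc4)cc3[C@@H](C(=O)c3ccc(OCc4ccccc4)cc3)[C@@H]2c2cc(OCc3ccccc3)cc(OCc3ccccc3)c2)cc1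
F3 | step 3 | (R)-[(1S,2R,3S)-4,6-bis(benzyloxy)-2-[3,5-bis(benzyloxy)phenyl]-3-[4-(benzyloxy)phenyl]-2,3-dihydro-1H-inden-1-yl][4-(benzyloxy)phenyl]methanol | c1ccccc1COc1ccc([C@H]2c3c(OCc4ccccc4)cc(OCc4ccccc4)cc3[C@@H]([C@@H](O)c3ccc(OCc4ccccc4)cc3)[C@@H]2c2cc(OCc3ccccc3)cc(OCc3ccccc3)c2)cc1
F4 | step 4 | (2R,3S,4S)-2,3-bis(3,5-dihydroxyphenyl)-4-hydroxy-1,4-bis(4-hydroxyphenyl)butan-1-one | Oc1ccc(cc1)[C@@H](O)[C@H](c1cc(O)cc(O)c1)[C@H](c1cc(O)cc(O)c1)C(=O)c1ccc(O)cc1
F5 | step 4 | 4-[(2S,3R)-2,3-bis(3,5-dihydroxyphenyl)-4-(4-hydroxyphenyl)-4-oxobutylidene]cyclohexa-2,5-dien-1-one | O=C1C=CC(C=C1)=C[C@H](c1cc(O)cc(O)c1)[C@H](c1cc(O)cc(O)c1)C(=O)c1ccc(O)cc1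
F6 | step 4 | [(1R,2S,3R)-2-(3,5-dihydroxyphenyl)-4,6-dihydroxy-3-(4-hydroxyphenyl)-2,3-dihydro-1H-inden-1-yl](4-hydroxyphenyl)methanone | Oc1ccc([C@@H]2c3c(O)cc(O)cc3[C@H](C(=O)c3ccc(O)cc3)[C@H]2c2cc(O)cc(O)c2)cc1
F7 | step 5 | (S)-[(1R,2S,3R)-4,6-bis(benzyloxy)-2-[3,5-bis(benzyloxy)phenyl]-3-[4-(benzyloxy)phenyl]-2,3-dihydro-1H-inden-1-yl][4-(benzyloxy)phenyl]methanol | c1ccccc1COc1ccc([C@@H]2c3c(OCc4ccccc4)cc(OCc4ccccc4)cc3[C@H]([C@H](O)c3ccc(OCc4ccccc4)cc3)[C@H]2c2cc(OCc3ccccc3)cc(OCc3ccccc3)c2)cc1
F8 | step 5 | (R)-[(1R,2S,3R)-4,6-bis(benzyloxy)-2-[3,5-bis(benzyloxy)phenyl]-3-[4-(benzyloxy)phenyl]-2,3-dihydro-1H-inden-1-yl][4-(benzyloxy)phenyl]methyl 4-nitrobenzoate | c1ccccc1COc1ccc([C@@H]2c3c(OCc4ccccc4)cc(OCc4ccccc4)cc3[C@H]([C@@H](OC(=O)c3ccc(cc3)[N+](=O)[O-])c3ccc(OCc4ccccc4)cc3)[C@H]2c2cc(OCc3ccccc3)cc(OCc3ccccc3)c2)cc1
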